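**Strategy**

The flavone is disconnected at C2 of ring C, the carbon bonded to C1' of ring B, to C3 and to O1. Since C3 can originate as the acetyl methyl of a ring A acetophenone and O1 as its ortho phenol oxygen, C2 is supplied as carbon monoxide: a single palladium-catalysed carbonylative ketone arylation forges both C1'–C2 and C2–C3 and delivers the open 1,3-diketone. Its precursors are 2-hydroxy-3,4,6-trimethoxyacetophenone, used as a preformed dianion in twofold amount so that no free amide base competes for the aroylpalladium species, and 1-iodo-2,3,4-trimethoxybenzene. Acid-catalysed closure of O1–C2 then completes ring C.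

Key step: step 4

Remark: carbon monoxide is counted as a numbered starting material, and diketone 9 is drawn in its diketo form although it should exist largely as the chelated enol.

**Route**

Step 1
Reactants: 1 3,4,5-trimethoxyphenol
Product: 2 1,2,3,5-tetramethoxybenzene
Conditions: MeI, K2CO3, acetone, reflux
Reagents that add atoms: iodomethane, CI
Why: Williamson-type O-methylation of the phenoxide by SN2 attack on iodomethane should be clean because the phenol is the only nucleophilic site.

Step 2
Reactants: 2 1,2,3,5-tetramethoxybenzene
Product: 4 1-(2-hydroxy-3,4,6-trimethoxyphenyl)ethanone, via 1-(2,3,4,6-tetramethoxyphenyl)ethanone 3 (not isolated)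
Conditions: AcCl, AlCl3, Et2O, 0 °C to rt; then ice-water
Reagents that add atoms: acetyl chloride, CC(Cl)=O
Why: Friedel–Crafts acylation can occur only at the one type of free ring position, and AlCl3 bound to the new carbonyl should then cleave the ortho methyl ether squeezed between the acetyl group and the neighbouring methoxy group, whose out-of-plane and more basic oxygen reacts in preference to the unbuttressed ortho ether, leaving the chelated phenol of 4.

Step 3
Reactants: 5 1,2,3-trimethoxybenzene
Product: 6 1-iodo-2,3,4-trimethoxybenzene
Conditions: NIS (1.05 equiv), CF3CO2H (cat.), MeCN, rt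
Reagents that add atoms: N-iodosuccinimide, O=C1CCC(=O)N1I
Why: Electrophilic aromatic iodination should go to C4, which is para to one in-plane methoxy group and ortho to another, whereas C5 is para only to the twisted central methoxy group, and one equivalent of the mild iodinating agent limits a second iodination.

Step 4
Reactants: 4 1-(2-hydroxy-3,4,6-trimethoxyphenyl)ethanone, 6 1-iodo-2,3,4-trimethoxybenzene, 7 carbon monoxide
Product: 9 1-(2-hydroxy-3,4,6-trimethoxyphenyl)-3-(2,3,4-trimethoxyphenyl)propane-1,3-dione, via disodium 3,5,6-trimethoxy-2-(1-oxidoethenyl)phenolate 8 (not isolated)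
Conditions: 4 (2 equiv), NaN(SiMe3)2 (4 equiv), THF, 0 °C; then 6 (1 equiv), Pd(dba)2 (5 mol %), Xantphos (5 mol %), CO (2 bar), THF–dioxane, 80 °C; then 1 M HCl
Reagents that add atoms: none
Why: Oxidative addition of 6 to zerovalent palladium gives an arylpalladium iodide, CO inserts into the palladium–aryl bond (forming C1'–C2) to give the aroylpalladium complex, the enolate carbon of 8 replaces iodide on palladium, and reductive elimination forms C2–C3. The closest known reaction type is the palladium-catalysed carbonylative alpha-arylation of ketone enolates with aryl iodides, which has also been applied to 2-hydroxyacetophenones on the way to flavones. No ring is closed and no stereocentre is formed. The step needs carbonylative coupling to beat direct alpha-arylation and a second CO insertion: the ortho methoxy group of 6 and the doubly ortho-substituted enolate slow direct aryl–enolate coupling, CO insertion into the electron-rich aryl–palladium bond is fast, and the wide bite angle of Xantphos should speed acyl reductive elimination before more CO is taken up. Selectivity between the carbon and oxygen sites of 8 is not critical, because an O-aroylated product would undergo Baker–Venkataraman acyl transfer to the same diketone under the basic conditions. The second equivalent of 8 serves as the base that deprotonates the more acidic diketone, so no free silylamide is present to form an aroyl amide, and the surplus 4 should be recovered at work-up.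

Step 5
Reactants: 9 1-(2-hydroxy-3,4,6-trimethoxyphenyl)-3-(2,3,4-trimethoxyphenyl)propane-1,3-dione
Product: 10 2',3',4',5,7,8-hexamethoxyflavone
Conditions: H2SO4 (cat.), AcOH, 100 °C
Reagents that add atoms: none
Why: Acid-catalysed cyclodehydration, the closing stage of a Baker–Venkataraman flavone synthesis, should proceed by 6-exo-trig addition of the phenol oxygen to the protonated aroyl carbonyl (forming O1–C2) and loss of water from the resulting 2-hydroxyflavanone hemiketal, conditions under which aryl methyl ethers should persist.

**Compound list**

1 | 3,4,5-trimethoxyphenol | COc1cc(O)cc(OC)c1OC | starting material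
2 | 1,2,3,5-tetramethoxybenzene | COc1cc(OC)c(OC)c(OC)c1 | intermediate
3 | 1-(2,3,4,6-tetramethoxyphenyl)ethanone | COc1cc(OC)c(C(C)=O)c(OC)c1OC | intermediate
4 | 1-(2-hydroxy-3,4,6-trimethoxyphenyl)ethanone | COc1cc(OC)c(C(C)=O)c(O)c1OC | intermediate
5 | 1,2,3-trimethoxybenzene | COc1cccc(OC)c1OC | starting material
6 | 1-iodo-2,3,4-trimethoxybenzene | COc1ccc(I)c(OC)c1OC | intermediate
7 | carbon monoxide | [C-]#[O+] | starting material
8 | disodium 3,5,6-trimethoxy-2-(1-oxidoethenyl)phenolate | [Na+].[Na+].C=C([O-])c1c(OC)cc(OC)c(OC)c1[O-] | intermediate
9 | 1-(2-hydroxy-3,4,6-trimethoxyphenyl)-3-(2,3,4-trimethoxyphenyl)propane-1,3-dione | COc1ccc(C(=O)CC(=O)c2c(OC)cc(OC)c(OC)c2O)c(OC)c1OC | intermediate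
10 | 2',3',4',5,7,8-hexamethoxyflavone (5,7,8-trimethoxy-2-(2,3,4-trimethoxyphenyl)-4H-chromen-4-one) | COc1ccc(-c2cc(=O)c3c(OC)cc(OC)c(OC)c3o2)c(OC)c1OC | target

**Step count**

Total step count: 5. Steps 4 and 5 could be run without purifying 9.
Longest linear sequence: 4 steps (steps 1, 2, 4 and 5). Step 3 is a one-step branch.

**Steps most likely to fail**

Step 4. Capture of the aroylpalladium intermediate by the hindered, chelating enolate may be too slow, so that hydrodeiodination of 6, non-carbonylative arylation or catalyst decomposition under CO takes over. The fallback sets out from 4 and comes back at 9; it brings in C2 at the carboxylic acid oxidation level instead of as CO. Phenol 4 would be O-acylated with commercial 2,3,4-trimethoxybenzoyl chloride (pyridine, DMAP cat., CH2Cl2, rt) to give 2-acetyl-3,5,6-trimethoxyphenyl 2,3,4-trimethoxybenzoate F1. Baker–Venkataraman rearrangement (KOH, pyridine, 50 °C; then dilute AcOH) would then move the aroyl group from oxygen to the acetyl carbon and give 9.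

Step 2. The Lewis-acid ether cleavage may not stop at the single buttressed ortho ether, so that the other ortho ether or two ethers are cleaved, or it may stall at 3. The fallback sets out from 2 and comes back at 4; it separates C–C bond formation from ether cleavage and makes the C–C bond with an aryl anion instead of by electrophilic substitution. Lithiation of 2 (n-BuLi, THF, 0 °C) at a ring C–H flanked by two methoxy groups would give (2,3,4,6-tetramethoxyphenyl)lithium F2. Acylation with N-methoxy-N-methylacetamide (−78 °C to rt; then 1 M HCl) would give 3, this time isolated. BCl3 (1.1 equiv, CH2Cl2, −78 to 0 °C; then water) should then cleave one ortho ether through the boron chelate and return 4.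

Step 5. Hot protic acid may cleave the C5 methyl ether, which lies peri to the C4 carbonyl, or sulfonate the electron-rich rings. The fallback sets out from 4 and comes back at 10; it closes ring C oxidatively from a chalcone without strong acid. Claisen–Schmidt condensation of 4 with commercial 2,3,4-trimethoxybenzaldehyde (KOH, EtOH, rt) would give (E)-1-(2-hydroxy-3,4,6-trimethoxyphenyl)-3-(2,3,4-trimethoxyphenyl)prop-2-en-1-one F3. Iodine (cat.) in DMSO at 120 °C should then effect oxa-Michael closure and dehydrogenation to 10.

**Further compounds**

F1 | step 4 | 2-acetyl-3,5,6-trimethoxyphenyl 2,3,4-trimethoxybenzoate | COc1ccc(C(=O)Oc2c(OC)c(OC)cc(OC)c2C(C)=O)c(OC)c1OC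
F2 | step 2 | (2,3,4,6-tetramethoxyphenyl)lithium | [Li]c1c(OC)cc(OC)c(OC)c1OC
F3 | step 5 | (E)-1-(2-hydroxy-3,4,6-trimethoxyphenyl)-3-(2,3,4-trimethoxyphenyl)prop-2-en-1-one | COc1ccc(/C=C/C(=O)c2c(OC)cc(OC)c(OC)c2O)c(OC)c1OC
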